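The readings are calculated with made-up constants, noise included.

In a one-step world, one substrate meets one reagent and gives one product, and the end state is a subtraction. Treat this catalysed flask that way first. The north-east run is the flask itself, followed so far.

| setting | north-east | south-west | flask |
|---|---|---|---|
| substrate | 0.80 M | 0.80 M | 0.80 M |
| reagent | 0.56 M | 0.38 M | 0.560 M |
| free catalyst | 1.6 mM | 1.6 mM | 1.6 mM |
| remark | the very flask that is asked about, followed so far | run made earlier |  |
| time |  |  | 25 h |

north-east run (percent of the substrate charged)

| time / h | product / % | substrate / % |
|---|---|---|
| 1.50 | 10.8 | 87.0 |
| 4.00 | 26.1 | 72.7 |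
| 8.00 | 48.4 | 53.6 |
| 20.0 | 68.4 | 29.7 |

south-west run (percent of the substrate charged)

| time / min | product / % | substrate / % |
|---|---|---|
| 5.00 | 2.8 | 99.4 |
| 12.0 | 1.2 | 98.7 |
| 25.0 | 3.6 | 97.1 |
| 60.0 | 7.0 | 95.0 |

(each reading ± 1 percentage point)

- violet: at 25 h add free catalyst, 100% of the amount charged, then wait 2.0 d
- red: change nothing and wait 2.0 d more
- amber: at 25 h add reagent, 100% of the amount charged, then wait 2.0 d
- ochre: at 25 h take out 90% of the product then present, then wait 2.0 d

* product, in percent of the substrate first charged, at 25 h
* which option adds most product ("none" when 2 percentage points or less is all one gets) (violet / red / amber / ochre / none)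
* product present, with what was taken out counted in, in percent of the substrate first charged, after violet
* product present, with what was taken out counted in, in percent of the substrate first charged, after ochre

- what is taken out of product is counted as made
- the earlier runs were read with a standard deviation of 1 percentage point
- additions bring no volume worth counting

Call reagent charged over substrate charged the ceiling: 70.0%. Reagent was never read, so take it as an assumption that each product costs one reagent. Then this is the most product you can get, in percent of the substrate charged. The ceiling stands below the whole charge, so reagent is the limiting reagent.

The north-east run approaches this ceiling. The gap to it is 22 percentage points at 8.00 h and 1.6 points at 20.0 h, which is near the scatter. My reckoning for 25 h is therefore the ceiling itself.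

Violet, red and ochre bring no reagent, so they leave the ceiling where it is. Amber lifts it to 140%, above the whole substrate, so amber can add up to 30 points. The wait of 2.0 d is longer than the 20.0 h in which the north-east run came to the ceiling's edge.

Was one number enough? Not quite. The south-west ceiling is 47.5%, but that run ends at 7.0% after 60.0 min, so it can't test the idea. The north-east readings end at the ceiling's edge and show no plateau, so a balance of forward and back reactions stopping nearby isn't excluded. My verdict on ochre, no gain, assumes no such balance.

The forecast gave 69%, which is 1 point below my figure. It chose amber, with 70% after violet and 70% after ochre, holding that “the coincidence with 70% favours exhaustion”.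

The flask gives 70.0%. Amber adds 30 points, and violet, red and ochre each add 0 points. Product stands at 70.0% after violet and 70.0% after ochre.

    reagent + free catalyst ⇌ catalyst intermediate A (K = 2.10 M⁻¹, k = 5800 M⁻¹ h⁻¹)
    catalyst intermediate A → catalyst intermediate B (k = 220 h⁻¹)
    substrate + catalyst intermediate B ⇌ catalyst intermediate C (K = 0.690 M⁻¹, k = 350 M⁻¹ h⁻¹)
    catalyst intermediate C → catalyst intermediate D (k = 250 h⁻¹)
    catalyst intermediate D → free catalyst + product (k = 320 h⁻¹)

The stop comes from the consumption of reagent. At 25.0 h this flask holds 0.00532% of its reagent still free, and the same run with that consumption taken away gives 96.0%, not 70.0%. Now take a second flask, like this one but with 0.20 M of substrate. Its ceiling is 280%, above the whole charge, so substrate should run out first. It does: 1.4% of its substrate stays free, product reaches 98.6%, and 65% of its reagent is still free.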